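(The readings stem from a simulated flask with constants of no real substance, and the scatter is random.)

The stirred vessel gets the same charge in Tuesday's, Wednesday's, Friday's and Saturday's, and the flasks differ in when it goes in. You suspect slow dosing buys a clearly better share, so here is my quick number.

| setting | midnight | dusk | winter | Wednesday's | Saturday's | Friday's | Tuesday's |
|---|---|---|---|---|---|---|---|
| starting material | 0.050 M | 0.034 M | 0.075 M | 0.050 M | 0.050 M (fed, over 50 min) | 0.050 M | 0.050 M |
| partner | 0.95 equiv | 0.95 equiv | 0.95 equiv | 0.950 equiv (in portions, 3, over 50 min) | 0.950 equiv | 0.950 equiv (fed, over 50 min) | 0.950 equiv |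
| remark | run made earlier | run made earlier | run made earlier | first portion at the start, last at 50 min | all else is in the flask from the start; the feed brings no volume worth counting | all else is in the flask from the start; the feed brings no volume worth counting | everything together at the start |
| time |  |  |  | 2.0 h | 2.0 h | 2.0 h | 2.0 h |

midnight run (percent of the starting material charged)

| time / min | mono adduct / % | double product / % |
|---|---|---|
| 15.0 | 12.8 | 0 |
| 40.0 | 25.3 | 0.6 |
| 80.0 | 36.4 | 0 |
| 120 | 45.4 | 1.6 |

dusk run (percent of the starting material charged)

| time / h | mono adduct / % | double product / % |
|---|---|---|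
| 0.333 | 12.5 | 0 |
| 0.833 | 22.4 | 0 |
| 1.50 | 31.4 | 0.3 |
| 2.50 | 41.1 | 2.1 |

winter run (percent of the starting material charged)

| time / h | mono adduct / % | double product / % |
|---|---|---|
| 0.200 | 16.2 | 0 |
| 0.417 | 28.0 | 0.3 |
| 1.00 | 41.3 | 1.6 |
| 2.50 | 55.3 | 5.0 |

(scatter of a reading: 1 percentage point)



- which flask leads in share of mono adduct in mono adduct plus double product ("all alike" within 1.5 percentage points) (Wednesday's / Saturday's / Friday's / Tuesday's / all alike)
- share of mono adduct in mono adduct plus double product at the end, Wednesday's
- share of mono adduct in mono adduct plus double product at the end, Saturday's
- share of mono adduct in mono adduct plus double product at the end, Friday's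
- share of mono adduct in mono adduct plus double product at the end, Tuesday's

Take the double product as mono adduct meeting partner a second time. Both steps then carry the same partner factor, and it divides out of their ratio. Let x be the fraction of the charge found as mono adduct plus double product and a the rest, taken as starting material left. Counting what has gone as mono adduct gives a first round of D = s(−ln a − x), and putting that back gives the share (x − D)/x. The last readings of the three runs give 0.140: s, the selectivity factor, the second step's rate constant over the first's. Those double-product readings carry a scatter of 1 percentage point, so s is a rough reading.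

Tuesday's has the midnight run's charge and time, so I take x from that run's last reading, 47.0 %, and my share for Tuesday's is 95.1 %. Dosing over 50 min makes the dosed material late by 25.0 min on average, so I read Wednesday's and Friday's off the midnight run at 95.0 min. That gives x = 40.4 %, less than Tuesday's, and a share of 96.1 %. Saturday's goes in with them as a rougher step, since its starting material arrives late. The gain is 1.00 point, smaller than the margin of 1.5 points, so I call the flasks alike.

The forecast, higher than mine, gives 96.8 % for Wednesday's, 96.4 % for Saturday's, 96.6 % for Friday's and 95.6 % for Tuesday's, and says “All shares land within about 1 point, so all alike”. The flasks give 96.8 %, 96.8 %, 96.8 % and 96.3 % in that order: all alike.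

    starting material + partner → mono adduct + by-product (k = 0.210 M⁻¹ min⁻¹)
    partner + mono adduct → double product + by-product (k = 0.0220 M⁻¹ min⁻¹)
    partner + double product → tris adduct + by-product (k = 0.0120 M⁻¹ min⁻¹)
    partner + tris adduct → tetra adduct + by-product (k = 0.580 M⁻¹ min⁻¹)
    2 starting material → homo dimer (k = 6.60 × 10⁻⁵ M⁻¹ min⁻¹)
    partner → decomposed reagent (k = 0.00280 min⁻¹)
    starting material + mono adduct → side product (k = 0.0110 M⁻¹ min⁻¹)

Wednesday's holds mono adduct plus double product of 42.1 % at 2.00 h, so its x is more than the value I took. With s at 0.140 the rule gives 95.8 % against the flask's 96.8 %. Now run Wednesday's recipe at 0.020 M of starting material. That neighbour ends with 23.6 % mono adduct and 0.362 % double product, so x is 24.0 % and the rule gives 98.0 %. The neighbour itself stands at a share of 98.5 %.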